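Ring C is cut at C4–C4a and O1–C8a, the two bonds that an aryl iodide can form at its ortho and ipso carbons in a palladium/norbornene (Catellani-type) annulation. The step exploits the adjacent C4a/C8a pair of ring A: iodine stands on C8a, the C8 formyl carbon (masked as a dioxolane) blocks the second ortho position, and C4a–H is the only site the palladacycle can reach. The partner is an (R)-3-bromo-2-arylpropan-1-ol that already carries ring B with its prenyl group and the C3 stereocentre, obtained by catalytic desymmetrisation of a 3-aryloxetane. One operation joins the two halves and closes ring C.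

Key step: step 10

Remarks: chroman numbering is used (O1, C2, C3, C4, C4a, C5 to C8, C8a; ring A is the benzo ring, ring B the 3-aryl group, ring C the pyran ring). The stereocentre of the target is read from the SMILES as (3R). Catalyst-bound organopalladium species of step 10 are described in words and carry no compound number. The enantiomer of the squaramide catalyst in step 5 is assumed to be chosen by a test reaction so that the (R)-bromo alcohol results. Compounds 1, 3, 9 and 13 are assumed to be commercial.

Step 1
Reactants: 1 3-methoxyphenol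
Product: 2 1-methoxy-3-(methoxymethoxy)benzene
Conditions: MOMCl, i-Pr2NEt, CH2Cl2, 0 °C to rt
Reagents that add atoms: chloromethyl methyl ether (MOMCl), COCCl
Why: Williamson-type O-alkylation of the phenol with the reactive α-chloro ether gives the MOM ether, which later acts as the stronger ortho-directing group and is removable by acid at the end.

Step 2
Reactants: 2 1-methoxy-3-(methoxymethoxy)benzene; 3 1-bromo-3-methylbut-2-ene (prenyl bromide)
Product: 5 1-methoxy-3-(methoxymethoxy)-2-(3-methylbut-2-en-1-yl)benzene, via 2-lithio aryl ether 4 (not isolated)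
Conditions: n-BuLi, THF, 0 °C; then CuBr·SMe2 (10 mol %), 3, −78 °C to rt
Reagents that add atoms: none
Why: Directed ortho-metalation takes place at the position flanked by both oxygen directing groups, and copper-catalysed SN2 allylic substitution at the primary carbon of prenyl bromide avoids the reverse-prenyl isomer.

Step 3
Reactants: 5 1-methoxy-3-(methoxymethoxy)-2-(3-methylbut-2-en-1-yl)benzene
Product: 8 [4-methoxy-2-(methoxymethoxy)-3-(3-methylbut-2-en-1-yl)phenyl]boronic acid, via aryllithium 6 (not isolated), via lithium aryltriisopropoxyborate 7 (not isolated)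
Conditions: n-BuLi, TMEDA, THF, −78 °C to 0 °C; B(Oi-Pr)3, −78 °C to rt; then AcOH, H2O, 0 °C
Reagents that add atoms: triisopropyl borate, CC(C)OB(OC(C)C)OC(C)C; water, O
Why: A second directed ortho-metalation is steered by the MOM ether, the stronger of the two directing groups, to its only free ortho position, and the aryllithium is trapped by the borate ester and hydrolysed (lithiation–borylation).

Step 4
Reactants: 8 [4-methoxy-2-(methoxymethoxy)-3-(3-methylbut-2-en-1-yl)phenyl]boronic acid; 9 3-iodooxetane
Product: 10 3-[4-methoxy-2-(methoxymethoxy)-3-(3-methylbut-2-en-1-yl)phenyl]oxetane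
Conditions: NiI2 (6 mol %), trans-2-aminocyclohexanol hydrochloride (6 mol %), NaN(SiMe3)2, i-PrOH, 80 °C
Reagents that add atoms: none
Why: Nickel-catalysed alkyl–aryl Suzuki–Miyaura coupling of a secondary alkyl iodide, a reaction established for 3-iodooxetane with arylboronic acids, should give the achiral oxetane with two enantiotopic CH2–O arms.

Step 5
Reactants: 10 3-[4-methoxy-2-(methoxymethoxy)-3-(3-methylbut-2-en-1-yl)phenyl]oxetane
Product: 12 (2R)-3-bromo-2-[4-methoxy-2-(methoxymethoxy)-3-(3-methylbut-2-en-1-yl)phenyl]propan-1-ol, via trimethylsilyl ether 11 (not isolated)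
Conditions: chiral arylpyrrolidine-derived squaramide (hydrogen-bond-donor catalyst, 5 mol %), TMSBr, t-BuOMe, −78 °C; then MeOH, citric acid (cat.), 0 °C
Reagents that add atoms: bromotrimethylsilane, C[Si](C)(C)Br
Why: In this hydrogen-bond-donor-catalysed enantioselective oxetane opening the squaramide binds the bromide of the silyl oxetanium ion pair and delivers it by SN2 attack to one of the two enantiotopic methylene carbons, so the prochiral benzylic carbon becomes the future C3 stereocentre under catalyst control, and methanolysis then frees the alcohol.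

Step 6
Reactants: 13 1-iodo-3,5-dimethoxybenzene
Product: 15 2-iodo-4,6-dimethoxybenzaldehyde, via aryl iminium salt 14 (not isolated)
Conditions: POCl3, DMF, 0 °C to 80 °C; then H2O, 0 °C
Reagents that add atoms: N,N-dimethylformamide, CN(C)C=O; water, O
Why: Vilsmeier–Haack formylation should occur para to one methoxy group and ortho to the other at the carbon next to iodine, the site preferred in 1-halo-3,5-dimethoxybenzenes over the more crowded position between the two methoxy groups.

Step 7
Reactants: 15 2-iodo-4,6-dimethoxybenzaldehyde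
Product: 17 2-hydroxy-6-iodo-4-methoxybenzaldehyde, via aryloxydichloroborane chelate 16 (not isolated)
Conditions: BCl3 (1.1 equiv), CH2Cl2, −78 °C to 0 °C; then H2O
Reagents that add atoms: none
Why: In this chelation-controlled ether cleavage BCl3 binds the carbonyl oxygen and the neighbouring methoxy oxygen, so chloride removes only the methyl group ortho to the aldehyde and the para methoxy group stays.

Step 8
Reactants: 17 2-hydroxy-6-iodo-4-methoxybenzaldehyde
Product: 18 2-iodo-4-methoxy-6-(methoxymethoxy)benzaldehyde
Conditions: MOMCl, i-Pr2NEt, CH2Cl2, 0 °C to rt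
Reagents that add atoms: chloromethyl methyl ether (MOMCl), COCCl
Why: O-alkylation of the phenol protects the future 7-hydroxyl in a form that is stable to the basic key step and is lost together with the other MOM group at the end.

Step 9
Reactants: 18 2-iodo-4-methoxy-6-(methoxymethoxy)benzaldehyde
Product: 19 2-[2-iodo-4-methoxy-6-(methoxymethoxy)phenyl]-1,3-dioxolane
Conditions: Me3SiOCH2CH2OSiMe3, TMSOTf (cat.), CH2Cl2, −78 °C; then pyridine
Reagents that add atoms: 1,2-bis(trimethylsilyloxy)ethane, C[Si](C)(C)OCCO[Si](C)(C)C
Why: Noyori acetalisation at low temperature masks the aldehyde, which would otherwise be attacked by the norbornyl palladium intermediate of step 10, without disturbing the MOM ether.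

Step 10
Reactants: 19 2-[2-iodo-4-methoxy-6-(methoxymethoxy)phenyl]-1,3-dioxolane; 12 (2R)-3-bromo-2-[4-methoxy-2-(methoxymethoxy)-3-(3-methylbut-2-en-1-yl)phenyl]propan-1-ol
Product: 20 (3R)-8-(1,3-dioxolan-2-yl)-5-methoxy-7-(methoxymethoxy)-3-[4-methoxy-2-(methoxymethoxy)-3-(3-methylbut-2-en-1-yl)phenyl]-3,4-dihydro-2H-chromene
Conditions: Pd(OAc)2 (10 mol %), RuPhos (20 mol %), norbornene (1 equiv), Cs2CO3 (3 equiv), 1,4-dioxane, 100 °C
Reagents that add atoms: none
Why: Proposed new method: oxidative addition of the C8a–I bond of 19 to zerovalent palladium, syn carbopalladation of norbornene and carbonate-assisted palladation of C4a–H give an aryl norbornyl palladacycle of divalent palladium, which takes up the primary C–Br bond of 12 by SN2-type oxidative addition to tetravalent palladium and forms C4–C4a by C(sp2)–C(sp3) reductive elimination. With both positions ortho to C8a now substituted, norbornene is expelled by β-carbon elimination, the aryl palladium bromide is captured by the tethered hydroxyl (deprotonated by Cs2CO3), and C(aryl)–O reductive elimination forms O1–C8a and returns zerovalent palladium. The closest known reaction types are the Catellani annulation of aryl iodides with epoxides to 2,3-dihydrobenzofurans (the same ortho alkylation followed by ipso C–O closure, with one ring atom fewer) and the ortho alkylation with ipso amination of bromoalkylamines to tetrahydroquinolines, so the six-membered C–O closure from a 3-bromopropanol is the untested element. Ring C closes as a formal [4+2] annulation of the O–C2–C3–C4 chain across the C4a–C8a edge of ring A, the ring-forming event being reductive elimination from a seven-membered aryl palladium alkoxide. No stereocentre is formed, since C3 was set in step 5 and lies β to both reacting centres, so it should be carried through unchanged as long as capture of 12 by the palladacycle is faster than base-induced loss of HBr. The step needs site selectivity, secured by the dioxolane on C8 and by the small C5 methoxy group that still allows palladation at C4a, and it needs C–O reductive elimination to outrun β-hydride elimination of the alkoxide, which the bulky electron-rich biaryl phosphine is meant to ensure.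

Step 11
Reactants: 20 (3R)-8-(1,3-dioxolan-2-yl)-5-methoxy-7-(methoxymethoxy)-3-[4-methoxy-2-(methoxymethoxy)-3-(3-methylbut-2-en-1-yl)phenyl]-3,4-dihydro-2H-chromene
Product: 21 (3R)-7-hydroxy-3-[2-hydroxy-4-methoxy-3-(3-methylbut-2-en-1-yl)phenyl]-5-methoxy-3,4-dihydro-2H-chromene-8-carbaldehyde
Conditions: HCl (2 M aq.), THF, 40 °C
Reagents that add atoms: water, O
Why: Acid-catalysed acetal hydrolysis should cleave both MOM ethers and the dioxolane in one operation, at a temperature low enough that the prenyl alkene is not protonated and without any effect on the C3 stereocentre.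

Compound list
1 | 3-methoxyphenol | COc1cccc(O)c1 | starting material
2 | 1-methoxy-3-(methoxymethoxy)benzene | COCOc1cccc(OC)c1 | intermediate
3 | 1-bromo-3-methylbut-2-ene (prenyl bromide) | CC(C)=CCBr | starting material
4 | [2-methoxy-6-(methoxymethoxy)phenyl]lithium | [Li]c1c(OC)cccc1OCOC | intermediate (not isolated)
5 | 1-methoxy-3-(methoxymethoxy)-2-(3-methylbut-2-en-1-yl)benzene | COCOc1cccc(OC)c1CC=C(C)C | intermediate
6 | [4-methoxy-2-(methoxymethoxy)-3-(3-methylbut-2-en-1-yl)phenyl]lithium | [Li]c1ccc(OC)c(CC=C(C)C)c1OCOC | intermediate (not isolated)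
7 | lithium [4-methoxy-2-(methoxymethoxy)-3-(3-methylbut-2-en-1-yl)phenyl]tri(propan-2-yloxy)borate | [Li+].CC(C)O[B-](OC(C)C)(OC(C)C)c1ccc(OC)c(CC=C(C)C)c1OCOC | intermediate (not isolated)
8 | [4-methoxy-2-(methoxymethoxy)-3-(3-methylbut-2-en-1-yl)phenyl]boronic acid | COCOc1c(B(O)O)ccc(OC)c1CC=C(C)C | intermediate
9 | 3-iodooxetane | IC1COC1 | starting material
10 | 3-[4-methoxy-2-(methoxymethoxy)-3-(3-methylbut-2-en-1-yl)phenyl]oxetane | COc1ccc(C2COC2)c(OCOC)c1CC=C(C)C | intermediate
11 | {(2R)-3-bromo-2-[4-methoxy-2-(methoxymethoxy)-3-(3-methylbut-2-en-1-yl)phenyl]propoxy}trimethylsilane | COc1ccc([C@@H](CBr)CO[Si](C)(C)C)c(OCOC)c1CC=C(C)C | intermediate (not isolated)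
12 | (2R)-3-bromo-2-[4-methoxy-2-(methoxymethoxy)-3-(3-methylbut-2-en-1-yl)phenyl]propan-1-ol | COc1ccc([C@@H](CBr)CO)c(OCOC)c1CC=C(C)C | intermediate
13 | 1-iodo-3,5-dimethoxybenzene | COc1cc(I)cc(OC)c1 | starting material
14 | N-[(2-iodo-4,6-dimethoxyphenyl)methylidene]-N-methylmethanaminium dichlorophosphate | COc1cc(I)c(C=[N+](C)C)c(OC)c1.[O-]P(=O)(Cl)Cl | intermediate (not isolated)
15 | 2-iodo-4,6-dimethoxybenzaldehyde | COc1cc(I)c(C=O)c(OC)c1 | intermediate
16 | dichloro(2-formyl-3-iodo-5-methoxyphenoxy)borane | COc1cc(I)c(C=O)c(OB(Cl)Cl)c1 | intermediate (not isolated)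
17 | 2-hydroxy-6-iodo-4-methoxybenzaldehyde | COc1cc(O)c(C=O)c(I)c1 | intermediate
18 | 2-iodo-4-methoxy-6-(methoxymethoxy)benzaldehyde | COCOc1cc(OC)cc(I)c1C=O | intermediate
19 | 2-[2-iodo-4-methoxy-6-(methoxymethoxy)phenyl]-1,3-dioxolane | COCOc1cc(OC)cc(I)c1C1OCCO1 | intermediate
20 | (3R)-8-(1,3-dioxolan-2-yl)-5-methoxy-7-(methoxymethoxy)-3-[4-methoxy-2-(methoxymethoxy)-3-(3-methylbut-2-en-1-yl)phenyl]-3,4-dihydro-2H-chromene | COc1ccc([C@@H]2COc3c(C4OCCO4)c(OCOC)cc(OC)c3C2)c(OCOC)c1CC=C(C)C | intermediate
21 | (3R)-7-hydroxy-3-[2-hydroxy-4-methoxy-3-(3-methylbut-2-en-1-yl)phenyl]-5-methoxy-3,4-dihydro-2H-chromene-8-carbaldehyde | COc1ccc([C@@H]2COc3c(C=O)c(O)cc(OC)c3C2)c(O)c1CC=C(C)C | target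

Total step count: 11
Longest linear sequence: 7 steps (steps 1 to 5, then 10 and 11)

Steps most likely to fail

1. Step 10 (Proposed new method). Base-induced E2 loss of HBr across the benzylic β-hydrogen of the bromo alcohol, or its intramolecular O-alkylation, may outrun capture by the palladacycle. In addition, β-hydride elimination from the palladium alkoxide (net ipso reduction) may win over C–O reductive elimination. The fallback uses known chemistry and makes the two bonds in separate steps, C4–C4a by Negishi coupling and O1–C8a by SNAr; it sets out from 12 and comes back to the route at 21. Commercial 2-fluoro-4,6-dimethoxybenzaldehyde would be demethylated ortho to the carbonyl (BCl3, CH2Cl2) to 2-fluoro-6-hydroxy-4-methoxybenzaldehyde F1. Bromination para to the phenol (NBS, MeCN, 0 °C) should give 3-bromo-2-fluoro-6-hydroxy-4-methoxybenzaldehyde F2, and protection (MOMCl, i-Pr2NEt) 3-bromo-2-fluoro-4-methoxy-6-(methoxymethoxy)benzaldehyde F3. Bromo alcohol 12 would be silylated (TBSCl, imidazole, DMF) to the tert-butyldimethylsilyl ether F4 and converted with Zn dust and LiCl in THF into the alkylzinc bromide F5. Coupling of F5 with F3 (Pd(OAc)2, SPhos, THF, 40 °C) should give the 3-alkylbenzaldehyde F6. Desilylation (Bu4NF, THF) to the alcohol F7 and treatment with K2CO3 in DMF at 60 °C should close ring C by displacement of the fluoride ortho to the formyl group, giving the chroman aldehyde F8. The conditions of step 11 would then remove the two MOM groups of F8 and deliver 21.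

2. Step 5. The silyl bromide may cleave the aryl MOM ether, adventitious HBr may add to the prenyl alkene, and the ortho-alkoxy group next to the oxetane may weaken the discrimination between the two enantiotopic methylene groups. The fallback replaces oxetane opening by enzymatic desymmetrisation of a 1,3-diol; it sets out from boronic acid 8 and comes back at 12. Suzuki–Miyaura coupling of 8 with 2-bromoprop-2-en-1-ol (Pd(PPh3)4, K2CO3, dioxane/H2O, 80 °C) would give the 2-arylprop-2-en-1-ol F9. Hydroboration with 9-BBN, which should take the 1,1-disubstituted alkene ahead of the trisubstituted prenyl alkene, and oxidation with NaBO3·4H2O would give the 2-arylpropane-1,3-diol F10. A lipase (Burkholderia cepacia lipase, vinyl acetate, t-BuOMe), selected by screening for the required sense, would acetylate one enantiotopic hydroxymethyl group to the (S)-monoacetate F11. Appel bromination (CBr4, PPh3, CH2Cl2, 0 °C), carried out at once to avoid acyl migration, would give the (R)-bromo acetate F12, and methanolysis (K2CO3, MeOH, 0 °C) would give 12.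

3. Step 4. Protodeboronation of the electron-rich ortho-alkoxy boronic acid in the basic alcoholic medium and slow transmetalation to nickel next to the MOM ether may starve the coupling. The fallback reverses the polarity of the coupling; it sets out from 5 and comes back at 10. Lithiation of 5 as in step 3 (through 6) and quenching with I2 at −78 °C would give the aryl iodide F13. Negishi coupling of F13 with oxetan-3-ylzinc iodide F14, prepared from 9 with Zn dust and LiCl in THF, under Pd(OAc)2 and CPhos in THF at rt should give 10.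

Further compounds
F1 | step 10 | 2-fluoro-6-hydroxy-4-methoxybenzaldehyde | COc1cc(O)c(C=O)c(F)c1
F2 | step 10 | 3-bromo-2-fluoro-6-hydroxy-4-methoxybenzaldehyde | COc1cc(O)c(C=O)c(F)c1Br
F3 | step 10 | 3-bromo-2-fluoro-4-methoxy-6-(methoxymethoxy)benzaldehyde | COCOc1cc(OC)c(Br)c(F)c1C=O
F4 | step 10 | tert-butyl{(2R)-3-bromo-2-[4-methoxy-2-(methoxymethoxy)-3-(3-methylbut-2-en-1-yl)phenyl]propoxy}dimethylsilane | COc1ccc([C@@H](CBr)CO[Si](C)(C)C(C)(C)C)c(OCOC)c1CC=C(C)C
F5 | step 10 | {(2R)-3-[tert-butyl(dimethyl)silyl]oxy-2-[4-methoxy-2-(methoxymethoxy)-3-(3-methylbut-2-en-1-yl)phenyl]propyl}zinc bromide | COc1ccc([C@@H](C[Zn]Br)CO[Si](C)(C)C(C)(C)C)c(OCOC)c1CC=C(C)C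
F6 | step 10 | 3-{(2R)-3-[tert-butyl(dimethyl)silyl]oxy-2-[4-methoxy-2-(methoxymethoxy)-3-(3-methylbut-2-en-1-yl)phenyl]propyl}-2-fluoro-4-methoxy-6-(methoxymethoxy)benzaldehyde | COc1ccc([C@@H](Cc2c(OC)cc(OCOC)c(C=O)c2F)CO[Si](C)(C)C(C)(C)C)c(OCOC)c1CC=C(C)C
F7 | step 10 | 2-fluoro-3-{(2R)-3-hydroxy-2-[4-methoxy-2-(methoxymethoxy)-3-(3-methylbut-2-en-1-yl)phenyl]propyl}-4-methoxy-6-(methoxymethoxy)benzaldehyde | COc1ccc([C@@H](Cc2c(OC)cc(OCOC)c(C=O)c2F)CO)c(OCOC)c1CC=C(C)C
F8 | step 10 | (3R)-5-methoxy-7-(methoxymethoxy)-3-[4-methoxy-2-(methoxymethoxy)-3-(3-methylbut-2-en-1-yl)phenyl]-3,4-dihydro-2H-chromene-8-carbaldehyde | COc1ccc([C@@H]2COc3c(C=O)c(OCOC)cc(OC)c3C2)c(OCOC)c1CC=C(C)C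
F9 | step 5 | 2-[4-methoxy-2-(methoxymethoxy)-3-(3-methylbut-2-en-1-yl)phenyl]prop-2-en-1-ol | COc1ccc(C(=C)CO)c(OCOC)c1CC=C(C)C
F10 | step 5 | 2-[4-methoxy-2-(methoxymethoxy)-3-(3-methylbut-2-en-1-yl)phenyl]propane-1,3-diol | COc1ccc(C(CO)CO)c(OCOC)c1CC=C(C)C
F11 | step 5 | (2S)-3-hydroxy-2-[4-methoxy-2-(methoxymethoxy)-3-(3-methylbut-2-en-1-yl)phenyl]propyl acetate | COc1ccc([C@@H](CO)COC(C)=O)c(OCOC)c1CC=C(C)C
F12 | step 5 | (2R)-3-bromo-2-[4-methoxy-2-(methoxymethoxy)-3-(3-methylbut-2-en-1-yl)phenyl]propyl acetate | COc1ccc([C@@H](CBr)COC(C)=O)c(OCOC)c1CC=C(C)C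
F13 | step 4 | 1-iodo-4-methoxy-2-(methoxymethoxy)-3-(3-methylbut-2-en-1-yl)benzene | COCOc1c(I)ccc(OC)c1CC=C(C)C
F14 | step 4 | oxetan-3-ylzinc iodide | I[Zn]C1COC1
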